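**Retrosynthetic overview**

1. Selaginellin U ⇐ its tris(methyl ether) by cleavage of three ArO–Me bonds in the last step; the four benzene rings are bought, and only the dienone (quinone methide) ring is constructed.
2. Six-membered quinone methide ring ⇐ four-membered ring: a 4-(diarylmethylidene)cyclobut-2-en-1-one plus acetylide; 1,2-addition, 4π ring opening and C–C closure place the two acetylide carbons between C1 (C–O) and C4 (C=CAr2) of the cyclobutene (4 → 6).
3. Enabling feature: the strained cyclobutene whose sp3 carbon C1 carries O⁻ and ethynyl and whose C4 carries the exocyclic diarylmethylidene double bond; ring opening turns C4=CAr2 into an allene whose central carbon (old C4) lies cis to the alkyne terminus, so closure leaves CAr2 exocyclic and para to C=O.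
4. Alkylidenecyclobutenone ⇐ allenylketene (4π closure) ⇐ 5,5-diarylpenta-3,4-dienoic acid ⇐ Reformatsky–Claisen shift of a propargylic bromoacetate ⇐ diaryl ketone + ethynyl Grignard reagent.
5. Diaryl ketone ⇐ 2,4-dibromotoluene: lithiation between the bromines and addition to anisaldehyde, oxidation, Suzuki coupling at the less hindered C–Br, Sonogashira coupling at the other; ring order: four-membered ring (step 7), then the six-membered dienone ring (step 8).

Key step: step 8

Remark: the target has no stereocentre and no configurationally stable axis (its SMILES carries no stereodescriptor), so there is no enantiomer to select; racemic or E/Z-mixed intermediates (4, 11–18) converge in step 8.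

Abbreviation used in names: Ar* = 4'-methoxy-3-[(4-methoxyphenyl)ethynyl]-4-methylbiphenyl-2-yl.

**Step 1**
Reactants: 1 2,4-dibromotoluene; 2 4-methoxybenzaldehyde
Product: 4 (2,6-dibromo-3-methylphenyl)(4-methoxyphenyl)methanol (racemic), via 2,6-dibromo-3-methylphenyllithium 3 (not isolated)
Conditions: LDA (1.05 equiv), THF, −78 °C, 1 h; 2, −78 → −40 °C; H2O
Reagents that add atoms: none
Why: Directed ortho-lithiation, in which the C–H flanked by both bromines is the most acidic site of 1 and the resulting 2,6-dibromoaryllithium (no driving force for a halogen dance, slow aryne formation at −78 °C) adds 1,2 to the aldehyde; the carbinol stereocentre is formed racemic and is removed in step 2.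

**Step 2**
Reactants: 4 (2,6-dibromo-3-methylphenyl)(4-methoxyphenyl)methanol
Product: 5 (2,6-dibromo-3-methylphenyl)(4-methoxyphenyl)methanone
Conditions: Dess–Martin periodinane (1.2 equiv), CH2Cl2, rt
Reagents that add atoms: none
Why: Dess–Martin oxidation of a secondary diaryl carbinol to the benzophenone, with no other oxidisable group present.

**Step 3**
Reactants: 5 (2,6-dibromo-3-methylphenyl)(4-methoxyphenyl)methanone; 6 (4-methoxyphenyl)boronic acid
Product: 7 (3-bromo-4'-methoxy-4-methylbiphenyl-2-yl)(4-methoxyphenyl)methanone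
Conditions: 6 (1.05 equiv), Pd(PPh3)4 (5 mol %), K2CO3, toluene/EtOH/H2O, 80 °C
Reagents that add atoms: none
Why: Site-selective Suzuki–Miyaura coupling, in which oxidative addition should prefer the C–Br bond with one ortho substituent over the one flanked by both the carbonyl and the methyl group, while one equivalent of boronic acid limits double coupling.

**Step 4**
Reactants: 7 (3-bromo-4'-methoxy-4-methylbiphenyl-2-yl)(4-methoxyphenyl)methanone; 8 1-ethynyl-4-methoxybenzene
Product: 9 Ar*(4-methoxyphenyl)methanone
Conditions: 8 (1.3 equiv), PdCl2(MeCN)2 (3 mol %), XPhos (9 mol %), Cs2CO3, MeCN, 80 °C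
Reagents that add atoms: none
Why: Copper-free Sonogashira coupling with a bulky biarylphosphine, the usual answer to a doubly ortho-substituted aryl bromide; leaving out copper avoids alkyne homocoupling.

**Step 5**
Reactants: 9 Ar*(4-methoxyphenyl)methanone; 10 ethynylmagnesium bromide
Product: 12 1-Ar*-1-(4-methoxyphenyl)prop-2-yn-1-yl bromoacetate (racemic), via bromomagnesium propargylic alkoxide 11 (not isolated)
Conditions: 10 (1.5 equiv), THF, 0 °C → rt; BrCH2COBr (3 equiv), −40 → 0 °C; filtered through basic alumina, used crude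
Reagents that add atoms: bromoacetyl bromide, BrCC(Br)=O
Why: 1,2-Addition of a small alkynyl Grignard reagent to the hindered diaryl ketone and O-acylation of the alkoxide in the same flask, which avoids isolating the ionisation-prone tertiary propargylic alcohol; the quaternary centre is racemic and disappears in step 6.

**Step 6**
Reactants: 12 1-Ar*-1-(4-methoxyphenyl)prop-2-yn-1-yl bromoacetate
Product: 14 5-Ar*-5-(4-methoxyphenyl)penta-3,4-dienoic acid (racemic allene), via bromozinc ester enolate 13 (not isolated)
Conditions: Zn dust (activated, 3 equiv), THF, 50 °C; cold 0.5 M HCl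
Reagents that add atoms: none
Why: Reformatsky–Claisen rearrangement, in which the zinc enolate of the propargylic ester undergoes a [3,3]-sigmatropic shift to the allenic acid, driven by carboxylate formation and relief of crowding at the quaternary carbon; a zinc enolate should leave the terminal alkyne C–H untouched, unlike lithium amide conditions.

**Step 7**
Reactants: 14 5-Ar*-5-(4-methoxyphenyl)penta-3,4-dienoic acid
Product: 17 4-[Ar*(4-methoxyphenyl)methylidene]cyclobut-2-en-1-one (E/Z mixture), via dienoyl chloride 15 (not isolated), via allenylketene 16 (not isolated)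
Conditions: 1-chloro-N,N,2-trimethylprop-1-en-1-amine (Ghosez reagent, 1.2 equiv), CH2Cl2, 0 °C → rt; then slow addition to i-Pr2NEt (1.5 equiv), toluene (0.01 M), 80 °C
Reagents that add atoms: none
Why: Neutral acid chloride formation, dehydrochlorination to the allenylketene and its 4π-electrocyclic ring closure (vinylketene/cyclobutenone manifold), which for allenylketenes should lie on the side of the 4-methylidenecyclobutenone; high dilution suppresses ketene dimerisation, and both double-bond isomers of 17 are usable.

**Step 8**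
Reactants: 17 4-[Ar*(4-methoxyphenyl)methylidene]cyclobut-2-en-1-one
Product: 21 4-[Ar*(4-methoxyphenyl)methylidene]cyclohexa-2,5-dien-1-one, via lithium cyclobutenolate 18 (not isolated), via enyne-allene enolate 19 (not isolated), via C-lithiated quinone methide 20 (not isolated)
Conditions: HC≡CLi (1.1 equiv, from acetylene and n-BuLi, excess acetylene purged with argon), THF, −78 °C, 30 min; −78 °C → rt (to 50 °C if needed); H2O, −40 °C
Reagents that add atoms: lithium acetylide, [Li]C#C
Why: Proposed new method: lithium acetylide adds 1,2 to the cyclobutenone carbonyl of 17, and the alkoxide 18 should undergo oxyanion-accelerated conrotatory 4π ring opening of the strained four-membered ring (C1–C4 bond) with the oxido group rotating outward and the ethynyl group inward, so that in the enolate 19 the alkyne terminus lies next to the central allene carbon (the former C4). Bond formation between these two carbons (C2–C7 cycloaromatisation of Myers–Saito type, in its anionic form an allowed 6π closure, 6-endo at the alkyne) closes the six-membered ring from the four cyclobutene carbons plus the two acetylide carbons, leaves the diarylmethylidene carbon exocyclic and para to the carbonyl, and gives the sp2 carbanion 20, which is protonated on quench to 21. The closest known reaction types are the Moore ring expansion of 4-alkynyl-4-hydroxycyclobutenones (4π opening, then enyne-ketene cyclisation with transfer of the hydroxyl hydrogen to the adjacent ring carbon), the Myers–Saito cyclisation of enyne-allenes and the oxyanion-accelerated ring opening of cyclobutenoxides. No stereocentre is formed. The step needs 1,2- rather than 1,4- or 1,6-addition (hard acetylide at −78 °C, fully substituted and crowded methide carbon), inward rotation of the alkyne (outward preference of O⁻) and six-membered rather than five-membered (C2–C6) closure (unsubstituted alkyne terminus, diaryl-stabilised exocyclic carbon). The driving forces are release of cyclobutene strain and formation of the cross-conjugated quinone methide.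

**Step 9**
Reactants: 21 4-[Ar*(4-methoxyphenyl)methylidene]cyclohexa-2,5-dien-1-one
Product: 22 Selaginellin U
Conditions: BBr3 (8 equiv), CH2Cl2, −78 → 0 °C; aq. NaHCO3
Reagents that add atoms: none
Why: Lewis-acid cleavage of the three aryl methyl ethers (BBr3 demethylation), during which the quinone methide is held as its O-borylated triarylmethyl cation and should return on aqueous work-up; low temperature should keep that cation from Friedel–Crafts closure onto the neighbouring aryl ring.

**Compound list**

1 | 2,4-dibromotoluene | Cc1ccc(Br)cc1Br | starting material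
2 | 4-methoxybenzaldehyde | COc1ccc(C=O)cc1 | starting material
3 | 2,6-dibromo-3-methylphenyllithium (not isolated) | [Li]c1c(Br)c(C)ccc1Br | intermediate
4 | (2,6-dibromo-3-methylphenyl)(4-methoxyphenyl)methanol (racemic) | COc1ccc(cc1)C(O)c1c(Br)c(C)ccc1Br | intermediate
5 | (2,6-dibromo-3-methylphenyl)(4-methoxyphenyl)methanone | COc1ccc(cc1)C(=O)c1c(Br)c(C)ccc1Br | intermediate
6 | (4-methoxyphenyl)boronic acid | COc1ccc(cc1)B(O)O | starting material
7 | (3-bromo-4'-methoxy-4-methylbiphenyl-2-yl)(4-methoxyphenyl)methanone | COc1ccc(cc1)C(=O)c1c(Br)c(C)ccc1-c1ccc(OC)cc1 | intermediate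
8 | 1-ethynyl-4-methoxybenzene | COc1ccc(cc1)C#C | starting material
9 | Ar*(4-methoxyphenyl)methanone | COc1ccc(cc1)C(=O)c1c(C#Cc2ccc(OC)cc2)c(C)ccc1-c1ccc(OC)cc1 | intermediate
10 | ethynylmagnesium bromide | C#C[Mg]Br | starting material
11 | bromomagnesium 1-Ar*-1-(4-methoxyphenyl)prop-2-yn-1-olate (racemic, not isolated) | COc1ccc(cc1)C(O[Mg]Br)(C#C)c1c(C#Cc2ccc(OC)cc2)c(C)ccc1-c1ccc(OC)cc1 | intermediate
12 | 1-Ar*-1-(4-methoxyphenyl)prop-2-yn-1-yl bromoacetate (racemic) | COc1ccc(cc1)C(OC(=O)CBr)(C#C)c1c(C#Cc2ccc(OC)cc2)c(C)ccc1-c1ccc(OC)cc1 | intermediate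
13 | bromozinc enolate of 12 (not isolated) | COc1ccc(cc1)C(OC(=C)O[Zn]Br)(C#C)c1c(C#Cc2ccc(OC)cc2)c(C)ccc1-c1ccc(OC)cc1 | intermediate
14 | 5-Ar*-5-(4-methoxyphenyl)penta-3,4-dienoic acid (racemic allene) | COc1ccc(cc1)C(=C=CCC(O)=O)c1c(C#Cc2ccc(OC)cc2)c(C)ccc1-c1ccc(OC)cc1 | intermediate
15 | 5-Ar*-5-(4-methoxyphenyl)penta-3,4-dienoyl chloride (not isolated) | COc1ccc(cc1)C(=C=CCC(Cl)=O)c1c(C#Cc2ccc(OC)cc2)c(C)ccc1-c1ccc(OC)cc1 | intermediate
16 | 5-Ar*-5-(4-methoxyphenyl)penta-1,3,4-trien-1-one (allenylketene, not isolated) | COc1ccc(cc1)C(=C=CC=C=O)c1c(C#Cc2ccc(OC)cc2)c(C)ccc1-c1ccc(OC)cc1 | intermediate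
17 | 4-[Ar*(4-methoxyphenyl)methylidene]cyclobut-2-en-1-one (E/Z mixture) | COc1ccc(cc1)C(=C1C=CC1=O)c1c(C#Cc2ccc(OC)cc2)c(C)ccc1-c1ccc(OC)cc1 | intermediate
18 | lithium 4-[Ar*(4-methoxyphenyl)methylidene]-1-ethynylcyclobut-2-en-1-olate (not isolated) | COc1ccc(cc1)C(=C1C=CC1(O[Li])C#C)c1c(C#Cc2ccc(OC)cc2)c(C)ccc1-c1ccc(OC)cc1 | intermediate
19 | lithium (3E)-7-Ar*-7-(4-methoxyphenyl)hepta-3,5,6-trien-1-yn-3-olate, alkyne cis to the allene (not isolated) | COc1ccc(cc1)C(=C=C/C=C(/O[Li])\C#C)c1c(C#Cc2ccc(OC)cc2)c(C)ccc1-c1ccc(OC)cc1 | intermediate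
20 | 2-lithio-4-[Ar*(4-methoxyphenyl)methylidene]cyclohexa-2,5-dien-1-one (not isolated) | COc1ccc(cc1)C(=C1C=CC(=O)C([Li])=C1)c1c(C#Cc2ccc(OC)cc2)c(C)ccc1-c1ccc(OC)cc1 | intermediate
21 | 4-[Ar*(4-methoxyphenyl)methylidene]cyclohexa-2,5-dien-1-one (tri-O-methyl Selaginellin U) | COc1ccc(cc1)C(=C1C=CC(=O)C=C1)c1c(C#Cc2ccc(OC)cc2)c(C)ccc1-c1ccc(OC)cc1 | intermediate
22 | Selaginellin U, 4-{[4'-hydroxy-3-[(4-hydroxyphenyl)ethynyl]-4-methylbiphenyl-2-yl](4-hydroxyphenyl)methylidene}cyclohexa-2,5-dien-1-one | Cc1ccc(-c2ccc(O)cc2)c(C(=C2C=CC(=O)C=C2)c2ccc(O)cc2)c1C#Cc1ccc(O)cc1 | target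

**Step count and risks**

Total steps: 9. Longest linear sequence: 9 steps (1 → 22).

Steps most likely to fail:

1. Step 8 (Proposed new method). The 4π opening of the alkylidenecyclobutenoxide to the allene may be slow, so that the alkoxide decomposes or the ring-opened enolate is protonated at its γ-carbon on quench to a conjugated dienynone that cannot close. The enyne-allene may also close in the five-membered mode, or the lithiated quinone methide may add to itself before protonation. Fallback with known chemistry, setting out from 9: addition of 4-methoxyphenylmagnesium bromide (THF, 0 °C → rt) should give the triaryl carbinol Ar*-bis(4-methoxyphenyl)methanol F1, and BBr3 (CH2Cl2, −78 → 0 °C) should cleave its four methyl ethers with loss of water and give 22 directly, where the fallback rejoins the route. This fallback gives up the four-to-six ring expansion and takes the ring from a bought anisyl group; it is held only to secure material.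

2. Step 7. The allenylketene may dimerise, or be re-protonated at its γ-carbon by the ammonium salt and isomerise to the conjugated dienoyl chloride, faster than it closes to the four-membered ring. Fallback, setting out from 9, builds the four-membered ring by an intermolecular ketene–allene [2+2] cycloaddition. Addition of (1-lithiovinyl)trimethylsilane (from (1-bromovinyl)trimethylsilane and t-BuLi, THF, −78 °C) should give the β-silyl allylic alcohol 1-Ar*-1-(4-methoxyphenyl)-2-(trimethylsilyl)prop-2-en-1-ol F2. Acid-induced Peterson elimination (cat. TsOH, CH2Cl2, 0 °C) should give the 1,1-diarylallene 1-Ar*-1-(4-methoxyphenyl)propa-1,2-diene F3. Dichloroketene (Cl3CCOCl, Zn–Cu, Et2O) should add across the terminal C=C to give 2,2-dichloro-4-[Ar*(4-methoxyphenyl)methylidene]cyclobutan-1-one F4. Zinc in acetic acid at rt should remove one chlorine to give 2-chloro-4-[Ar*(4-methoxyphenyl)methylidene]cyclobutan-1-one F5, and triethylamine should eliminate HCl to give 17, where the fallback rejoins the route.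

3. Step 6. The tertiary, doubly benzylic propargylic ester may ionise (assisted by zinc halide) before the enolate forms, or the zinc enolate may be quenched by the terminal alkyne C–H. Fallback, setting out from 9, uses an orthoester Claisen rearrangement instead. Ethynylmagnesium bromide with aqueous NH4Cl work-up should give the propargylic alcohol 1-Ar*-1-(4-methoxyphenyl)prop-2-yn-1-ol F6. Johnson–Claisen rearrangement (triethyl orthoacetate, cat. propionic acid, 110 °C) should give ethyl 5-Ar*-5-(4-methoxyphenyl)penta-3,4-dienoate F7. Saponification (LiOH, THF/H2O, 0 °C, to limit isomerisation to the 2,4-dienoate) should give 14, where the fallback rejoins the route.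

Further compounds
F1 | step 8 | Ar*-bis(4-methoxyphenyl)methanol | COc1ccc(cc1)C(O)(c1ccc(OC)cc1)c1c(C#Cc2ccc(OC)cc2)c(C)ccc1-c1ccc(OC)cc1
F2 | step 7 | 1-Ar*-1-(4-methoxyphenyl)-2-(trimethylsilyl)prop-2-en-1-ol (racemic) | COc1ccc(cc1)C(O)(C(=C)[Si](C)(C)C)c1c(C#Cc2ccc(OC)cc2)c(C)ccc1-c1ccc(OC)cc1
F3 | step 7 | 1-Ar*-1-(4-methoxyphenyl)propa-1,2-diene | COc1ccc(cc1)C(=C=C)c1c(C#Cc2ccc(OC)cc2)c(C)ccc1-c1ccc(OC)cc1
F4 | step 7 | 2,2-dichloro-4-[Ar*(4-methoxyphenyl)methylidene]cyclobutan-1-one (E/Z mixture) | COc1ccc(cc1)C(=C1CC(Cl)(Cl)C1=O)c1c(C#Cc2ccc(OC)cc2)c(C)ccc1-c1ccc(OC)cc1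
F5 | step 7 | 2-chloro-4-[Ar*(4-methoxyphenyl)methylidene]cyclobutan-1-one (racemic, E/Z mixture) | COc1ccc(cc1)C(=C1CC(Cl)C1=O)c1c(C#Cc2ccc(OC)cc2)c(C)ccc1-c1ccc(OC)cc1
F6 | step 6 | 1-Ar*-1-(4-methoxyphenyl)prop-2-yn-1-ol (racemic) | COc1ccc(cc1)C(O)(C#C)c1c(C#Cc2ccc(OC)cc2)c(C)ccc1-c1ccc(OC)cc1
F7 | step 6 | ethyl 5-Ar*-5-(4-methoxyphenyl)penta-3,4-dienoate (racemic allene) | COc1ccc(cc1)C(=C=CCC(=O)OCC)c1c(C#Cc2ccc(OC)cc2)c(C)ccc1-c1ccc(OC)cc1
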